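**Plan**

- Retrosynthetic cuts: the C1–C8a bond (lactone carbonyl to ring A), the C2'–C3' bond of the side chain, the mevalonate ester C–O bond, and the C4–aryl and C3–C1' bonds, which both go back to the three carbons of (S)-epichlorohydrin.
- Forward order: aryl Grignard plus (S)-epichlorohydrin, then vinyl Grignard, then a benzyl oxalate on O2; separately (R)-mevalonolactone is opened, silylated and esterified with (S)-but-3-en-2-ol; cross-metathesis joins the chain.
- One hydrogenation then saturates the alkene and removes three benzyl groups; ring B (the lactone) is closed last, followed by desilylation.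
- Enabling feature: ring A is a hydroquinone (C5–OH and C8–OH para). As the 1,4-benzoquinone, C8a is the free β-carbon of the enone C5(=O)–C4a=C8a and lies six atoms from a carbonyl radical held on O2.
- Helpers: the carboxyl of a half-oxalate on O2 (lost as CO2) and the quinone oxidation level (returned to hydroquinone by dithionite).
- Stereochemistry: C3 (R) from (S)-epichlorohydrin, C4' (S) from (S)-but-3-en-2-ol, the mevalonate centre (R) from (R)-mevalonolactone; no stereocentre is made or broken in the route.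

Key step: step 9

Remark: atom labels follow isochroman-1-one numbering (C1 lactone carbonyl, O2, C3, C4, C4a, C5–C8, C8a; ring A benzene, ring B lactone), with the side chain C1'–C5' counted from C3. Alkene 16 is drawn as the E isomer; its geometry is erased in step 8.

**Step 1**
Reactants: 1 2-bromobenzene-1,4-diol (bromohydroquinone)
Product: 2 2-bromo-1,4-bis(benzyloxy)benzene
Conditions: BnBr (2.4 equiv), K2CO3 (3 equiv), DMF, rt, argon
Reagents that add atoms: benzyl bromide BrCc1ccccc1
Why: Williamson ether synthesis on both phenols; benzyl is chosen so that the arene protection later falls together with the benzyl oxalate in one hydrogenolysis.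

**Step 2**
Reactants: 2 2-bromo-1,4-bis(benzyloxy)benzene; 3 (S)-epichlorohydrin
Product: 6 (2S)-2-{[2,5-bis(benzyloxy)phenyl]methyl}oxirane, via aryl Grignard reagent 4 (not isolated), via chlorohydrin 5 (not isolated)
Conditions: Mg, THF, 50 °C; CuI (10 mol %), 3, THF, −40 → 0 °C; aq. work-up; K2CO3, MeOH, rt
Reagents that add atoms: none
Why: Copper-catalysed Grignard opening at the epoxide CH2 (not chloride displacement) followed by base-induced chlorohydrin-to-epoxide closure; the stereocentre is never a reaction site, so the configuration of 3 is carried into 6 and becomes C3 (R).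

**Step 3**
Reactants: 6 (2S)-2-{[2,5-bis(benzyloxy)phenyl]methyl}oxirane
Product: 7 (2R)-1-[2,5-bis(benzyloxy)phenyl]pent-4-en-2-ol
Conditions: vinylmagnesium bromide (2 equiv), CuI (10 mol %), THF, −30 → 0 °C
Reagents that add atoms: vinylmagnesium bromide C=C[Mg]Br
Why: Copper-catalysed Grignard opening of a terminal epoxide at its CH2 should give the homoallylic alcohol with the carbinol centre untouched.

**Step 4**
Reactants: 7 (2R)-1-[2,5-bis(benzyloxy)phenyl]pent-4-en-2-ol
Product: 9 benzyl (2R)-1-[2,5-bis(benzyloxy)phenyl]pent-4-en-2-yl oxalate, via chlorooxoacetate 8 (not isolated)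
Conditions: (COCl)2 (3 equiv), CH2Cl2, 0 °C → rt; evaporate; BnOH, pyridine, CH2Cl2, 0 °C
Reagents that add atoms: oxalyl chloride O=C(Cl)C(Cl)=O; benzyl alcohol OCc1ccccc1
Why: Acylation of the secondary alcohol with oxalyl chloride and esterification of the resulting acid chloride should give the mixed oxalate, placing the future C1 on O2 while no other hydroxyl is present.

**Step 5**
Reactants: 10 (R)-mevalonolactone
Product: 13 (3R)-5-[(tert-butyldiphenylsilyl)oxy]-3-hydroxy-3-methylpentanoic acid, via potassium mevalonate 11 (not isolated), via silyl ester 12 (not isolated)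
Conditions: KOH (1.05 equiv), H2O/MeOH, rt; evaporate; TBDPSCl (2.3 equiv), imidazole, DMF, rt; K2CO3, MeOH/THF/H2O, rt; aq. KHSO4 to pH 4
Reagents that add atoms: potassium hydroxide [K+].[OH-]; tert-butyl(chloro)diphenylsilane CC(C)(C)[Si](Cl)(c1ccccc1)c1ccccc1
Why: Saponification of the δ-lactone, silylation of carboxylate and primary hydroxyl (the tertiary hydroxyl is too hindered) and selective cleavage of the labile silyl ester should give the acid; the stereocentre is not involved.

**Step 6**
Reactants: 13 (3R)-5-[(tert-butyldiphenylsilyl)oxy]-3-hydroxy-3-methylpentanoic acid; 14 (S)-but-3-en-2-ol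
Product: 15 (2S)-but-3-en-2-yl (3R)-5-[(tert-butyldiphenylsilyl)oxy]-3-hydroxy-3-methylpentanoate
Conditions: DCC (1.2 equiv), DMAP (10 mol %), 14 (1.5 equiv), CH2Cl2, 0 °C → rt
Reagents that add atoms: none
Why: Steglich esterification proceeds with retention at the carbinol centre, and the hindered tertiary hydroxyl should not compete.

**Step 7**
Reactants: 9 benzyl (2R)-1-[2,5-bis(benzyloxy)phenyl]pent-4-en-2-yl oxalate; 15 (2S)-but-3-en-2-yl (3R)-5-[(tert-butyldiphenylsilyl)oxy]-3-hydroxy-3-methylpentanoate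
Product: 16 benzyl (2R,4E,6S)-1-[2,5-bis(benzyloxy)phenyl]-6-{[(3R)-5-[(tert-butyldiphenylsilyl)oxy]-3-hydroxy-3-methylpentanoyl]oxy}hept-4-en-2-yl oxalate
Conditions: second-generation Grubbs catalyst (H2IMes)(PCy3)Cl2Ru=CHPh (5 mol %), 9 (2 equiv), CH2Cl2, 40 °C
Reagents that add atoms: none
Why: Olefin cross-metathesis between a fast homoallylic alkene (in excess) and a branched allylic ester that homodimerises slowly should favour the cross product and forms the C2'–C3' bond.

**Step 8**
Reactants: 16 benzyl (2R,4E,6S)-1-[2,5-bis(benzyloxy)phenyl]-6-{[(3R)-5-[(tert-butyldiphenylsilyl)oxy]-3-hydroxy-3-methylpentanoyl]oxy}hept-4-en-2-yl oxalate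
Product: 17 2-{[(2R,6S)-6-{[(3R)-5-[(tert-butyldiphenylsilyl)oxy]-3-hydroxy-3-methylpentanoyl]oxy}-1-(2,5-dihydroxyphenyl)heptan-2-yl]oxy}-2-oxoacetic acid
Conditions: H2 (1 atm), Pd/C (10 %), EtOAc, rt; filtered under argon, used crude
Reagents that add atoms: none
Why: Heterogeneous hydrogenation saturates the alkene and hydrogenolysis removes the two aryl benzyl ethers and the benzyl ester, so one operation should unveil both the hydroquinone and the half-oxalate.

**Step 9**
Reactants: 17 2-{[(2R,6S)-6-{[(3R)-5-[(tert-butyldiphenylsilyl)oxy]-3-hydroxy-3-methylpentanoyl]oxy}-1-(2,5-dihydroxyphenyl)heptan-2-yl]oxy}-2-oxoacetic acid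
Product: 20 (2S)-5-[(3R)-5,8-dihydroxy-1-oxo-3,4-dihydro-1H-isochromen-3-yl]pentan-2-yl (3R)-5-[(tert-butyldiphenylsilyl)oxy]-3-hydroxy-3-methylpentanoate, via quinone half-oxalate 18 (not isolated), via quinone lactone 19 (not isolated)
Conditions: AgNO3 (20 mol %), (NH4)2S2O8 (3 equiv), MeCN/H2O (1:1), 0.01 M, 45 °C; then aq. Na2S2O4, rt
Reagents that add atoms: none
Why: Proposed new method: persulfate first oxidises the hydroquinone to quinone 18; divalent silver then oxidises the half-oxalate carboxylate, loss of CO2 gives the secondary alkoxycarbonyl radical RO–C(=O)•, this adds to C8a (the unsubstituted β-carbon of the C5(=O)–C4a=C8a enone), and the adduct radical is oxidised and deprotonated to quinone lactone 19, which dithionite reduces to the hydroquinone. The closest known reaction types are the silver/persulfate decarboxylative alkylation of quinones with carboxylic acids (Jacobsen–Torssell type) and the Minisci-type alkoxycarbonylation of protonated heteroarenes with oxalic acid monoesters; closure of an alkoxycarbonyl radical onto a quinone is not precedented. Ring B closes by a 6-endo-trig radical addition, whereas the 5-exo alternative would have to attack the fully substituted C4a and give a spiro radical that cannot be oxidised to a quinone and should revert or ring-expand to the same product. No stereocentre is formed, and C3 keeps its configuration because its C–O bond is never broken (the radical sits on the carbonyl carbon). The step needs cyclisation to outrun loss of a second CO2 (slow for a secondary, non-stabilised alkyl group), intermolecular addition (suppressed by dilution) and oxidation elsewhere (silver decarboxylation is inner-sphere at the only carboxylate); regiochemistry is fixed by the tether, since only C8a is within reach of a six-membered transition state and it is polarity-matched to the nucleophilic acyl-type radical.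

**Step 10**
Reactants: 20 (2S)-5-[(3R)-5,8-dihydroxy-1-oxo-3,4-dihydro-1H-isochromen-3-yl]pentan-2-yl (3R)-5-[(tert-butyldiphenylsilyl)oxy]-3-hydroxy-3-methylpentanoate
Product: 21 aspergimarin C, (2S)-5-[(3R)-5,8-dihydroxy-1-oxo-3,4-dihydro-1H-isochromen-3-yl]pentan-2-yl (3R)-3,5-dihydroxy-3-methylpentanoate
Conditions: HF·pyridine, pyridine/THF, 0 °C → rt
Reagents that add atoms: none
Why: Fluoride-mediated Si–O cleavage under buffered, mildly acidic conditions should free the primary alcohol without touching the esters, the lactone or the hydroquinone.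

**Compound list**

1 | 2-bromobenzene-1,4-diol (bromohydroquinone) | Oc1ccc(O)c(Br)c1 | starting material
2 | 2-bromo-1,4-bis(benzyloxy)benzene | Brc1cc(OCc2ccccc2)ccc1OCc1ccccc1 | intermediate
3 | (S)-epichlorohydrin, (2S)-2-(chloromethyl)oxirane | ClC[C@@H]1CO1 | starting material
4 | [2,5-bis(benzyloxy)phenyl]magnesium bromide | Br[Mg]c1cc(OCc2ccccc2)ccc1OCc1ccccc1 | intermediate
5 | (2S)-1-[2,5-bis(benzyloxy)phenyl]-3-chloropropan-2-ol | ClC[C@@H](O)Cc1cc(OCc2ccccc2)ccc1OCc1ccccc1 | intermediate
6 | (2S)-2-{[2,5-bis(benzyloxy)phenyl]methyl}oxirane | C(c1cc(OCc2ccccc2)ccc1OCc1ccccc1)[C@H]1CO1 | intermediate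
7 | (2R)-1-[2,5-bis(benzyloxy)phenyl]pent-4-en-2-ol | C=CC[C@@H](O)Cc1cc(OCc2ccccc2)ccc1OCc1ccccc1 | intermediate
8 | (2R)-1-[2,5-bis(benzyloxy)phenyl]pent-4-en-2-yl 2-chloro-2-oxoacetate | C=CC[C@H](Cc1cc(OCc2ccccc2)ccc1OCc1ccccc1)OC(=O)C(Cl)=O | intermediate
9 | benzyl (2R)-1-[2,5-bis(benzyloxy)phenyl]pent-4-en-2-yl oxalate | C=CC[C@H](Cc1cc(OCc2ccccc2)ccc1OCc1ccccc1)OC(=O)C(=O)OCc1ccccc1 | intermediate
10 | (R)-mevalonolactone, (4R)-4-hydroxy-4-methyloxan-2-one | C[C@@]1(O)CCOC(=O)C1 | starting material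
11 | potassium (3R)-3,5-dihydroxy-3-methylpentanoate | [K+].[O-]C(=O)C[C@](C)(O)CCO | intermediate
12 | tert-butyldiphenylsilyl (3R)-5-[(tert-butyldiphenylsilyl)oxy]-3-hydroxy-3-methylpentanoate | CC(C)(C)[Si](c1ccccc1)(c1ccccc1)OC(=O)C[C@](C)(O)CCO[Si](c1ccccc1)(c1ccccc1)C(C)(C)C | intermediate
13 | (3R)-5-[(tert-butyldiphenylsilyl)oxy]-3-hydroxy-3-methylpentanoic acid | OC(=O)C[C@](C)(O)CCO[Si](c1ccccc1)(c1ccccc1)C(C)(C)C | intermediate
14 | (S)-but-3-en-2-ol | C[C@H](O)C=C | starting material
15 | (2S)-but-3-en-2-yl (3R)-5-[(tert-butyldiphenylsilyl)oxy]-3-hydroxy-3-methylpentanoate | C=C[C@H](C)OC(=O)C[C@](C)(O)CCO[Si](c1ccccc1)(c1ccccc1)C(C)(C)C | intermediate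
16 | benzyl (2R,4E,6S)-1-[2,5-bis(benzyloxy)phenyl]-6-{[(3R)-5-[(tert-butyldiphenylsilyl)oxy]-3-hydroxy-3-methylpentanoyl]oxy}hept-4-en-2-yl oxalate | C[C@@H](/C=C/C[C@H](Cc1cc(OCc2ccccc2)ccc1OCc1ccccc1)OC(=O)C(=O)OCc1ccccc1)OC(=O)C[C@](C)(O)CCO[Si](c1ccccc1)(c1ccccc1)C(C)(C)C | intermediate
17 | 2-{[(2R,6S)-6-{[(3R)-5-[(tert-butyldiphenylsilyl)oxy]-3-hydroxy-3-methylpentanoyl]oxy}-1-(2,5-dihydroxyphenyl)heptan-2-yl]oxy}-2-oxoacetic acid | C[C@@H](CCC[C@H](Cc1cc(O)ccc1O)OC(=O)C(O)=O)OC(=O)C[C@](C)(O)CCO[Si](c1ccccc1)(c1ccccc1)C(C)(C)C | intermediate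
18 | 2-{[(2R,6S)-6-{[(3R)-5-[(tert-butyldiphenylsilyl)oxy]-3-hydroxy-3-methylpentanoyl]oxy}-1-(3,6-dioxocyclohexa-1,4-dien-1-yl)heptan-2-yl]oxy}-2-oxoacetic acid | C[C@@H](CCC[C@H](CC1=CC(=O)C=CC1=O)OC(=O)C(O)=O)OC(=O)C[C@](C)(O)CCO[Si](c1ccccc1)(c1ccccc1)C(C)(C)C | intermediate
19 | (2S)-5-[(3R)-1,5,8-trioxo-3,4,5,8-tetrahydro-1H-isochromen-3-yl]pentan-2-yl (3R)-5-[(tert-butyldiphenylsilyl)oxy]-3-hydroxy-3-methylpentanoate | C[C@@H](CCC[C@@H]1CC2=C(C(=O)O1)C(=O)C=CC2=O)OC(=O)C[C@](C)(O)CCO[Si](c1ccccc1)(c1ccccc1)C(C)(C)C | intermediate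
20 | (2S)-5-[(3R)-5,8-dihydroxy-1-oxo-3,4-dihydro-1H-isochromen-3-yl]pentan-2-yl (3R)-5-[(tert-butyldiphenylsilyl)oxy]-3-hydroxy-3-methylpentanoate | C[C@@H](CCC[C@@H]1Cc2c(O)ccc(O)c2C(=O)O1)OC(=O)C[C@](C)(O)CCO[Si](c1ccccc1)(c1ccccc1)C(C)(C)C | intermediate
21 | aspergimarin C, (2S)-5-[(3R)-5,8-dihydroxy-1-oxo-3,4-dihydro-1H-isochromen-3-yl]pentan-2-yl (3R)-3,5-dihydroxy-3-methylpentanoate | C[C@@H](CCC[C@@H]1Cc2c(O)ccc(O)c2C(=O)O1)OC(=O)C[C@](C)(O)CCO | target

**Count and risks**

Total step count: 10. Longest linear sequence: 8 steps (steps 1, 2, 3, 4, 7, 8, 9, 10).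

Steps most likely to fail:

1. Step 9. The alkoxycarbonyl radical may lose CO2 before it closes, the half-oxalate may hydrolyse in the warm aqueous acid, radicals may add between molecules, or water may add to the acylquinone before the reductive quench. The fallback uses known chemistry, sets out from 7 and 15 and comes back at 20. Cross-metathesis of the free alcohol 7 with 15 (second-generation Grubbs catalyst, CH2Cl2, 40 °C) should give the hydroxy alkene F1. Homogeneous hydrogenation (H2, RhCl(PPh3)3, toluene), which leaves aryl benzyl ethers alone, should give the saturated alcohol F2. Hydroxyl-directed ortho C–H carbonylation (Pd(OAc)2, a mono-N-protected amino acid ligand such as N-Boc-leucine, AgOAc, Li2CO3, CO 1 atm, 1,2-dichloroethane, 100 °C) is a known divalent-palladium route from 2-arylethanols to isochroman-1-ones; here the only free position ortho to the side chain is C8a, and the step should give the dibenzyl lactone F3. Hydrogenolysis (H2, Pd/C, EtOAc) then gives 20.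

2. Step 8. Hydrogenolysis of the allylic C–O bond (loss of the mevalonate ester) may compete with saturation of the alkene, and the half-oxalate may be cleaved on handling. The fallback sets out from 16 and comes back at 17. Diimide reduction (2-nitrobenzenesulfonylhydrazide, Et3N, CH2Cl2, rt) should saturate only the alkene and give the saturated tribenzyl compound F4, which has no allylic oxygen; hydrogenolysis (H2, Pd/C, EtOAc) then gives 17.

3. Step 7. The branched allylic ester may couple slowly, leaving homodimerisation of 9 and alkene migration as the main processes. The fallback sets out from 9 and 14 and comes back at 16, reversing the order of C–C and C–O bond formation. Cross-metathesis of 9 with an excess of the small, free alcohol 14 (same catalyst) should give the allylic alcohol F5; Steglich esterification of F5 with acid 13 (DCC, DMAP, CH2Cl2) then gives 16.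

**Further compounds**

F1 | step 9 | (2S,3E,6R)-7-[2,5-bis(benzyloxy)phenyl]-6-hydroxyhept-3-en-2-yl (3R)-5-[(tert-butyldiphenylsilyl)oxy]-3-hydroxy-3-methylpentanoate | C[C@@H](/C=C/C[C@@H](O)Cc1cc(OCc2ccccc2)ccc1OCc1ccccc1)OC(=O)C[C@](C)(O)CCO[Si](c1ccccc1)(c1ccccc1)C(C)(C)C
F2 | step 9 | (2S,6R)-7-[2,5-bis(benzyloxy)phenyl]-6-hydroxyheptan-2-yl (3R)-5-[(tert-butyldiphenylsilyl)oxy]-3-hydroxy-3-methylpentanoate | C[C@@H](CCC[C@@H](O)Cc1cc(OCc2ccccc2)ccc1OCc1ccccc1)OC(=O)C[C@](C)(O)CCO[Si](c1ccccc1)(c1ccccc1)C(C)(C)C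
F3 | step 9 | (2S)-5-[(3R)-5,8-bis(benzyloxy)-1-oxo-3,4-dihydro-1H-isochromen-3-yl]pentan-2-yl (3R)-5-[(tert-butyldiphenylsilyl)oxy]-3-hydroxy-3-methylpentanoate | C[C@@H](CCC[C@@H]1Cc2c(OCc3ccccc3)ccc(OCc3ccccc3)c2C(=O)O1)OC(=O)C[C@](C)(O)CCO[Si](c1ccccc1)(c1ccccc1)C(C)(C)C
F4 | step 8 | benzyl (2R,6S)-1-[2,5-bis(benzyloxy)phenyl]-6-{[(3R)-5-[(tert-butyldiphenylsilyl)oxy]-3-hydroxy-3-methylpentanoyl]oxy}heptan-2-yl oxalate | C[C@@H](CCC[C@H](Cc1cc(OCc2ccccc2)ccc1OCc1ccccc1)OC(=O)C(=O)OCc1ccccc1)OC(=O)C[C@](C)(O)CCO[Si](c1ccccc1)(c1ccccc1)C(C)(C)C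
F5 | step 7 | benzyl (2R,4E,6S)-1-[2,5-bis(benzyloxy)phenyl]-6-hydroxyhept-4-en-2-yl oxalate | C[C@H](O)/C=C/C[C@H](Cc1cc(OCc2ccccc2)ccc1OCc1ccccc1)OC(=O)C(=O)OCc1ccccc1
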